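**Retrosynthetic overview**

- Feature: in the side chain, the stereocentre C1' (CH(CH3) on chromene C6) is separated by the alkene carbon C2' (=CH) from C3' (=C(CH3) on benzofuran C2). C2' and C3' are therefore treated as the two carbons of a ketene that forms when C1' migrates, with retention, from an acyl carbon to a diazo carbon.
- Disconnections: C3'–CH3 (Negishi coupling on a Z-enol triflate); benzofuran C2–C3' and C1'–C2' (photochemical Wolff shift of diazoketone 12, capture of ketene 21 by 2-lithiobenzofuran 22, O-triflation); C1' from asymmetric hydrogenation of a 2-arylacrylic acid.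
- Ring order: pyran ring B is closed first onto benzene ring A (step 1, chromene). Furan ring C is closed onto benzene ring D (step 8, benzofuran). No ring is formed in or after the key step.
- Protecting groups: the benzofuran phenol is carried as a TBS ether, not an acetal ether, because an acetal at O6 would direct lithiation to C7 between the two oxygens. The acetyl group is carried as a dioxolane. Both are removed at the end by fluoride and brief dilute acid.

Key step: step 11

Remark: the sense of induction in step 5 is assigned by analogy with 2-(6-methoxy-2-naphthyl)acrylic acid, where the (S)-ligand gives the (S)-acid; if the ortho-methoxy group reversed it, the other ligand enantiomer would be used.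

**Route**

Step 1
Reactants: 1 4-bromo-3-methoxyphenol; 2 3-methylbut-2-enal
Product: 4 6-bromo-7-methoxy-2,2-dimethyl-2H-chromene, via ortho-quinone methide 3 (not isolated)
Conditions: PhB(OH)2 (1 equiv), AcOH, toluene, reflux, Dean–Stark
Reagents that add atoms: none
Why: Phenylboronic acid-templated ortho-condensation of a phenol with an enal (chromenylation) should join the aldehyde carbon to C6 of the phenol, which is para to OMe and less hindered than C2, and the resulting ortho-quinone methide 3 closes pyran ring B by oxa-6π-electrocyclisation.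

Step 2
Reactants: 4 6-bromo-7-methoxy-2,2-dimethyl-2H-chromene; 5 ethyl pyruvate
Product: 7 ethyl 2-hydroxy-2-(7-methoxy-2,2-dimethyl-2H-chromen-6-yl)propanoate (racemic), via aryllithium 6 (not isolated)
Conditions: n-BuLi, THF, −78 °C; cannulate into 5 (1.5 equiv), THF, −78 °C; NH4Cl (aq)
Reagents that add atoms: none
Why: Bromine–lithium exchange followed by 1,2-addition of the aryllithium to the ketone carbonyl of the α-keto ester, which is far more electrophilic than the ester, with inverse addition at −78 °C to hold back enolisation; the new carbinol centre is racemic and is removed in step 3.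

Step 3
Reactants: 7 ethyl 2-hydroxy-2-(7-methoxy-2,2-dimethyl-2H-chromen-6-yl)propanoate
Product: 8 ethyl 2-(7-methoxy-2,2-dimethyl-2H-chromen-6-yl)acrylate
Conditions: Burgess reagent, toluene, 50 °C
Reagents that add atoms: none
Why: Burgess dehydration (syn-elimination of the sulfamate ester) of a tertiary benzylic alcohol whose only β-hydrogens are on the methyl group, so the 1,1-disubstituted acrylate is the only alkene that can form and no acid touches the chromene.

Step 4
Reactants: 8 ethyl 2-(7-methoxy-2,2-dimethyl-2H-chromen-6-yl)acrylate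
Product: 9 2-(7-methoxy-2,2-dimethyl-2H-chromen-6-yl)acrylic acid
Conditions: LiOH, THF/H2O, 0 → 25 °C; then 1 M HCl to pH 3, 0 °C
Reagents that add atoms: lithium hydroxide, [Li+].[OH-]
Why: Saponification of the ethyl ester with hydroxide in the absence of an alcohol co-solvent, which avoids conjugate addition of alkoxide to the 2-arylacrylate.

Step 5
Reactants: 9 2-(7-methoxy-2,2-dimethyl-2H-chromen-6-yl)acrylic acid
Product: 10 (R)-2-(7-methoxy-2,2-dimethyl-2H-chromen-6-yl)propanoic acid
Conditions: Ru(OAc)2[(R)-BINAP] (1 mol %), H2 (100 atm), MeOH, 20 °C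
Reagents that add atoms: none
Why: Carboxylate-directed asymmetric hydrogenation of a 2-arylacrylic acid with a ruthenium BINAP diacetate (Noyori type) should deliver H2 to one face of the C=CH2 bond and set C1' as (R) under ligand control, while the chromene C3=C4 bond, which has no coordinating group, is expected to remain.

Step 6
Reactants: 10 (R)-2-(7-methoxy-2,2-dimethyl-2H-chromen-6-yl)propanoic acid
Product: 12 (R)-1-diazo-3-(7-methoxy-2,2-dimethyl-2H-chromen-6-yl)butan-2-one, via mixed anhydride 11 (not isolated)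
Conditions: i-BuOCOCl, N-methylmorpholine, THF, −20 °C; then CH2N2, Et2O, −20 → 0 °C
Reagents that add atoms: diazomethane, C=[N+]=[N-]
Why: Acylation of diazomethane by a mixed carbonic anhydride (first stage of the Arndt–Eistert sequence) at low temperature with a weak hindered base, so that the α-aryl stereocentre is not deprotonated and C1' keeps its configuration.

Step 7
Reactants: 13 2,4-dihydroxyacetophenone
Product: 14 1-(2,4-dihydroxy-5-iodophenyl)ethanone
Conditions: ICl, AcOH, 25 °C
Reagents that add atoms: iodine monochloride, ClI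
Why: Electrophilic aromatic iodination of the resorcinol ring under acidic conditions is expected at C5, which is ortho to the free 4-OH and para to the chelated 2-OH and is less hindered than C3 between the two oxygens.

Step 8
Reactants: 14 1-(2,4-dihydroxy-5-iodophenyl)ethanone; 15 ethynyltrimethylsilane
Product: 18 1-(6-hydroxybenzofuran-5-yl)ethanone, via alkynylphenol 16 (not isolated), via 2-silylbenzofuran 17 (not isolated)
Conditions: PdCl2(PPh3)2 (3 mol %), CuI (5 mol %), Et3N, DMF, 25 → 70 °C; then TBAF, THF, 25 °C; NH4Cl (aq)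
Reagents that add atoms: none
Why: Sonogashira coupling followed in the same pot by metal-promoted 5-endo-dig attack of the adjacent 4-OH on the alkyne (domino coupling–cycloisomerisation, closing furan ring C) and fluoride protodesilylation of the 2-silylbenzofuran; only the 4-OH is ortho to the alkyne, so the linear 5-acetyl-6-hydroxybenzofuran is the only ring isomer that can form.

Step 9
Reactants: 18 1-(6-hydroxybenzofuran-5-yl)ethanone
Product: 19 1-[6-(tert-butyldimethylsilyloxy)benzofuran-5-yl]ethanone
Conditions: TBSCl, imidazole, DMF, 25 °C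
Reagents that add atoms: tert-butyldimethylsilyl chloride, CC(C)(C)[Si](C)(C)Cl
Why: Standard silylation of a phenol, chosen because the bulky silyl ether does not direct lithiation to C7 and is later removed by fluoride without acid.

Step 10
Reactants: 19 1-[6-(tert-butyldimethylsilyloxy)benzofuran-5-yl]ethanone
Product: 20 tert-butyldimethyl{[5-(2-methyl-1,3-dioxolan-2-yl)benzofuran-6-yl]oxy}silane
Conditions: (TMSOCH2)2 (2 equiv), TMSOTf (10 mol %), CH2Cl2, −78 → −20 °C; pyridine
Reagents that add atoms: 1,2-bis(trimethylsilyloxy)ethane, C[Si](C)(C)OCCO[Si](C)(C)C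
Why: Noyori ketalisation under aprotic conditions, driven by formation of hexamethyldisiloxane, should convert the aryl methyl ketone into its dioxolane without cleaving the aryl silyl ether, and masks the acetyl group against organolithiums.

Step 11
Reactants: 12 (R)-1-diazo-3-(7-methoxy-2,2-dimethyl-2H-chromen-6-yl)butan-2-one; 20 tert-butyldimethyl{[5-(2-methyl-1,3-dioxolan-2-yl)benzofuran-6-yl]oxy}silane
Product: 24 (S,Z)-1-[6-(tert-butyldimethylsilyloxy)-5-(2-methyl-1,3-dioxolan-2-yl)benzofuran-2-yl]-3-(7-methoxy-2,2-dimethyl-2H-chromen-6-yl)but-1-en-1-yl trifluoromethanesulfonate, via ketene 21 (not isolated), via 2-lithiobenzofuran 22 (not isolated), via lithium enolate 23 (not isolated)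
Conditions: 12, THF (0.02 M), 395 nm LED, −78 °C; cannulate into 22 [from 20 (1.3 equiv), n-BuLi (1.25 equiv), THF, −78 °C]; then PhNTf2 (1.6 equiv), −78 → 0 °C
Reagents that add atoms: N-phenylbis(trifluoromethanesulfonimide), O=S(=O)(N(c1ccccc1)S(=O)(=O)C(F)(F)F)C(F)(F)F
Why: Proposed new method: irradiation into the weak n→π* band of the s-Z diazoketone at 395 nm, above the absorption edge of the chromene so that its pyran ring is not photo-opened, expels N2 with concerted 1,2-shift of C1' from the acyl carbon to the diazo carbon (new C1'–C2' bond, with the retention at the migrating carbon that is general for Wolff shifts) and gives monosubstituted ketene 21 with C3' as its carbonyl carbon. Cannulation of the cold dilute ketene into a slight excess of 2-lithiobenzofuran 22 forms the benzofuran C2–C3' bond by attack on the ketene carbon in the plane of the C2' substituents from the side of hydrogen, away from the branched C1', so that lithium enolate 23 carries O cis to C1', and O-sulfonylation with PhNTf2 fixes this as the (Z)-enol triflate. The closest known reactions are the photochemical Arndt–Eistert homologation, in which the ketene is taken up by O- or N-nucleophiles, and the addition of organolithiums to ketenes generated in the flask from hindered aryl ester enolates, which gives enolates of defined geometry that are then O-silylated or O-acylated; their union on a photogenerated ketene next to a stereocentre, with O-triflation, is the untested part. No ring is closed and no stereocentre is created: C1' is only carried over, and the one new stereo-element, the C2'=C3' geometry, is controlled by the approach of the nucleophile past H and not past C1'. The step needs C-addition to outrun ketene dimerisation, deprotonation at C2' and acylation of enolate 23 by further ketene, which the low temperature, the dilution, the inverse addition and the excess of the weakly basic heteroaryllithium should secure.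

Step 12
Reactants: 24 (S,Z)-enol triflate
Product: 25 tert-butyl{[2-((S,E)-4-(7-methoxy-2,2-dimethyl-2H-chromen-6-yl)pent-2-en-2-yl)-5-(2-methyl-1,3-dioxolan-2-yl)benzofuran-6-yl]oxy}dimethylsilane
Conditions: MeZnCl (3 equiv), Pd(PPh3)4 (5 mol %), THF, 50 °C
Reagents that add atoms: methylzinc chloride, C[Zn]Cl
Why: Negishi coupling of an alkenyl triflate, in which oxidative addition to zerovalent palladium, transmetalation and reductive elimination all proceed with retention at the sp2 carbon, so methyl takes the place of the triflate cis to C1' and the alkene is E (the descriptor changes from Z only through the priority rules).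

Step 13
Reactants: 25 silyl ether dioxolane of the target
Product: 27 1-{6-hydroxy-2-[(S,E)-4-(7-methoxy-2,2-dimethyl-2H-chromen-6-yl)pent-2-en-2-yl]benzofuran-5-yl}ethanone (target CNP0347774.1), via phenol ketal 26 (not isolated)
Conditions: TBAF, THF, 0 °C; then 0.5 M HCl (aq), 25 °C
Reagents that add atoms: water, O
Why: Fluoride cleavage of the aryl silyl ether followed by dilute-acid hydrolysis of the 2-aryl-2-methyldioxolane, which is fast for an electron-rich ortho-hydroxyaryl ketal, so that the exposure of the chromene and of the trisubstituted alkene to acid is brief and neither C1' nor the alkene geometry should be affected.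

**Compound list**

1 | 4-bromo-3-methoxyphenol | COc1cc(O)ccc1Br | starting material
2 | 3-methylbut-2-enal | CC(C)=CC=O | starting material
3 | 4-bromo-3-methoxy-6-(3-methylbut-2-en-1-ylidene)cyclohexa-2,4-dien-1-one (ortho-quinone methide) | COC1=CC(=O)C(=CC=C(C)C)C=C1Br | intermediate
4 | 6-bromo-7-methoxy-2,2-dimethyl-2H-chromene | COc1cc2c(cc1Br)C=CC(C)(C)O2 | intermediate
5 | ethyl pyruvate | CCOC(=O)C(C)=O | starting material
6 | (7-methoxy-2,2-dimethyl-2H-chromen-6-yl)lithium | COc1cc2c(cc1[Li])C=CC(C)(C)O2 | intermediate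
7 | ethyl 2-hydroxy-2-(7-methoxy-2,2-dimethyl-2H-chromen-6-yl)propanoate (racemic) | COc1cc2c(cc1C(C)(O)C(=O)OCC)C=CC(C)(C)O2 | intermediate
8 | ethyl 2-(7-methoxy-2,2-dimethyl-2H-chromen-6-yl)acrylate | COc1cc2c(cc1C(=C)C(=O)OCC)C=CC(C)(C)O2 | intermediate
9 | 2-(7-methoxy-2,2-dimethyl-2H-chromen-6-yl)acrylic acid | COc1cc2c(cc1C(=C)C(=O)O)C=CC(C)(C)O2 | intermediate
10 | (R)-2-(7-methoxy-2,2-dimethyl-2H-chromen-6-yl)propanoic acid | COc1cc2c(cc1[C@@H](C)C(=O)O)C=CC(C)(C)O2 | intermediate
11 | isobutyl carbonic (R)-2-(7-methoxy-2,2-dimethyl-2H-chromen-6-yl)propanoic anhydride | COc1cc2c(cc1[C@@H](C)C(=O)OC(=O)OCC(C)C)C=CC(C)(C)O2 | intermediate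
12 | (R)-1-diazo-3-(7-methoxy-2,2-dimethyl-2H-chromen-6-yl)butan-2-one | COc1cc2c(cc1[C@@H](C)C(=O)C=[N+]=[N-])C=CC(C)(C)O2 | intermediate
13 | 2,4-dihydroxyacetophenone | CC(=O)c1ccc(O)cc1O | starting material
14 | 1-(2,4-dihydroxy-5-iodophenyl)ethanone | CC(=O)c1cc(I)c(O)cc1O | intermediate
15 | ethynyltrimethylsilane | C#C[Si](C)(C)C | starting material
16 | 1-{2,4-dihydroxy-5-[(trimethylsilyl)ethynyl]phenyl}ethanone | CC(=O)c1cc(C#C[Si](C)(C)C)c(O)cc1O | intermediate
17 | 1-[6-hydroxy-2-(trimethylsilyl)benzofuran-5-yl]ethanone | CC(=O)c1cc2cc([Si](C)(C)C)oc2cc1O | intermediate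
18 | 1-(6-hydroxybenzofuran-5-yl)ethanone | CC(=O)c1cc2ccoc2cc1O | intermediate
19 | 1-[6-(tert-butyldimethylsilyloxy)benzofuran-5-yl]ethanone | CC(=O)c1cc2ccoc2cc1O[Si](C)(C)C(C)(C)C | intermediate
20 | tert-butyldimethyl{[5-(2-methyl-1,3-dioxolan-2-yl)benzofuran-6-yl]oxy}silane | CC1(OCCO1)c1cc2ccoc2cc1O[Si](C)(C)C(C)(C)C | intermediate
21 | (S)-3-(7-methoxy-2,2-dimethyl-2H-chromen-6-yl)but-1-en-1-one (ketene) | COc1cc2c(cc1[C@@H](C)C=C=O)C=CC(C)(C)O2 | intermediate
22 | [6-(tert-butyldimethylsilyloxy)-5-(2-methyl-1,3-dioxolan-2-yl)benzofuran-2-yl]lithium | CC1(OCCO1)c1cc2cc([Li])oc2cc1O[Si](C)(C)C(C)(C)C | intermediate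
23 | lithium (S,Z)-1-[6-(tert-butyldimethylsilyloxy)-5-(2-methyl-1,3-dioxolan-2-yl)benzofuran-2-yl]-3-(7-methoxy-2,2-dimethyl-2H-chromen-6-yl)but-1-en-1-olate | COc1cc2c(cc1[C@@H](C)/C=C(\O[Li])c1cc3cc(C4(C)OCCO4)c(O[Si](C)(C)C(C)(C)C)cc3o1)C=CC(C)(C)O2 | intermediate
24 | (S,Z)-1-[6-(tert-butyldimethylsilyloxy)-5-(2-methyl-1,3-dioxolan-2-yl)benzofuran-2-yl]-3-(7-methoxy-2,2-dimethyl-2H-chromen-6-yl)but-1-en-1-yl trifluoromethanesulfonate | COc1cc2c(cc1[C@@H](C)/C=C(\OS(=O)(=O)C(F)(F)F)c1cc3cc(C4(C)OCCO4)c(O[Si](C)(C)C(C)(C)C)cc3o1)C=CC(C)(C)O2 | intermediate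
25 | tert-butyl{[2-((S,E)-4-(7-methoxy-2,2-dimethyl-2H-chromen-6-yl)pent-2-en-2-yl)-5-(2-methyl-1,3-dioxolan-2-yl)benzofuran-6-yl]oxy}dimethylsilane | COc1cc2c(cc1[C@@H](C)/C=C(\C)c1cc3cc(C4(C)OCCO4)c(O[Si](C)(C)C(C)(C)C)cc3o1)C=CC(C)(C)O2 | intermediate
26 | 2-[(S,E)-4-(7-methoxy-2,2-dimethyl-2H-chromen-6-yl)pent-2-en-2-yl]-5-(2-methyl-1,3-dioxolan-2-yl)benzofuran-6-ol | COc1cc2c(cc1[C@@H](C)/C=C(\C)c1cc3cc(C4(C)OCCO4)c(O)cc3o1)C=CC(C)(C)O2 | intermediate
27 | 1-{6-hydroxy-2-[(S,E)-4-(7-methoxy-2,2-dimethyl-2H-chromen-6-yl)pent-2-en-2-yl]benzofuran-5-yl}ethanone | COc1cc2c(cc1[C@@H](C)/C=C(\C)c1cc3cc(C(C)=O)c(O)cc3o1)C=CC(C)(C)O2 | target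

**Step count and risks**

Total step count: 13. Longest linear sequence: 9 steps (steps 1 to 6, then 11, 12 and 13), from 4-bromo-3-methoxyphenol.

Steps most likely to fail:

1. Step 11 (proposed new method). The ketene may dimerise or be deprotonated at C2' before the carbon–carbon bond forms, the pyran ring may photo-open if the lamp emits below about 350 nm, or O-sulfonylation of the enolate may be slow. The fallback uses known chemistry, sets out from 12 and comes back at 24. The Wolff rearrangement of 12 is run in its established Arndt–Eistert form (PhCO2Ag, Et3N, THF, −20 → 25 °C) in the presence of N,O-dimethylhydroxylamine, so that the ketene is taken up as the Weinreb amide (S)-N-methoxy-N-methyl-3-(7-methoxy-2,2-dimethyl-2H-chromen-6-yl)butanamide F1. Addition of 2-lithiobenzofuran 22 (from 20 and n-BuLi, THF, −78 °C) to F1 should give the ketone (S)-1-[6-(tert-butyldimethylsilyloxy)-5-(2-methyl-1,3-dioxolan-2-yl)benzofuran-2-yl]-3-(7-methoxy-2,2-dimethyl-2H-chromen-6-yl)butan-1-one F2, in which C1' is β to the carbonyl and cannot epimerise. Enolisation of F2 with KN(SiMe3)2 (THF, −78 °C) and trapping with PhNTf2 should give enol triflate 24, since aryl alkyl ketones form the enolate with O cis to the β-substituent.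

2. Step 5. Facial selectivity may be poor on an acrylic acid whose aryl group carries an ortho-methoxy substituent, or the chromene C3=C4 bond may be reduced as well. The fallback sets out from 4 and comes back at 10, and sets C1' by auxiliary-controlled alkylation. Negishi coupling of 4 with BrZnCH2CO2Et (Pd2(dba)3, XPhos, THF, 60 °C) should give ethyl 2-(7-methoxy-2,2-dimethyl-2H-chromen-6-yl)acetate F3, and LiOH (THF/H2O) gives 2-(7-methoxy-2,2-dimethyl-2H-chromen-6-yl)acetic acid F4. Activation with pivaloyl chloride and Et3N and reaction with lithiated (R)-4-benzyloxazolidin-2-one gives (R)-4-benzyl-3-[2-(7-methoxy-2,2-dimethyl-2H-chromen-6-yl)acetyl]oxazolidin-2-one F5. Its enolate (NaN(SiMe3)2, THF, −78 °C) is methylated with MeI anti to the benzyl group to give (R)-4-benzyl-3-[(R)-2-(7-methoxy-2,2-dimethyl-2H-chromen-6-yl)propanoyl]oxazolidin-2-one F6. LiOH and H2O2 (THF/H2O, 0 °C) then release acid 10.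

3. Step 10. Ketalisation of the hindered, electron-rich ortho-silyloxy aryl ketone may stall, or the silyl ether may be lost under the Lewis acid. The fallback sets out from 18 and comes back at 27, and masks the acetyl group as a silyl enol ether. TBSOTf (2.5 equiv) and Et3N (CH2Cl2, 0 °C) should give tert-butyl{[1-(6-{[tert-butyl(dimethyl)silyl]oxy}benzofuran-5-yl)vinyl]oxy}dimethylsilane F7. This is lithiated with n-BuLi (THF, −78 °C) to [6-(tert-butyldimethylsilyloxy)-5-(1-(tert-butyldimethylsilyloxy)vinyl)benzofuran-2-yl]lithium F8. F8 captures ketene 21 under the conditions of step 11 to give the lithium (S,Z)-enolate F9, which is O-triflated with PhNTf2 to the (S,Z)-enol triflate F10. Coupling with MeZnCl and Pd(PPh3)4 as in step 12 gives the (S,E)-bis-silyl compound F11. TBAF with AcOH (THF, 0 °C) then removes both silyl groups, the enol ether returning the acetyl group, to give 27 without any acid stronger than acetic acid.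

**Further compounds**

F1 | step 11 | (S)-N-methoxy-N-methyl-3-(7-methoxy-2,2-dimethyl-2H-chromen-6-yl)butanamide | COc1cc2c(cc1[C@@H](C)CC(=O)N(C)OC)C=CC(C)(C)O2
F2 | step 11 | (S)-1-[6-(tert-butyldimethylsilyloxy)-5-(2-methyl-1,3-dioxolan-2-yl)benzofuran-2-yl]-3-(7-methoxy-2,2-dimethyl-2H-chromen-6-yl)butan-1-one | COc1cc2c(cc1[C@@H](C)CC(=O)c1cc3cc(C4(C)OCCO4)c(O[Si](C)(C)C(C)(C)C)cc3o1)C=CC(C)(C)O2
F3 | step 5 | ethyl 2-(7-methoxy-2,2-dimethyl-2H-chromen-6-yl)acetate | COc1cc2c(cc1CC(=O)OCC)C=CC(C)(C)O2
F4 | step 5 | 2-(7-methoxy-2,2-dimethyl-2H-chromen-6-yl)acetic acid | COc1cc2c(cc1CC(=O)O)C=CC(C)(C)O2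
F5 | step 5 | (R)-4-benzyl-3-[2-(7-methoxy-2,2-dimethyl-2H-chromen-6-yl)acetyl]oxazolidin-2-one | COc1cc2c(cc1CC(=O)N1[C@H](Cc3ccccc3)COC1=O)C=CC(C)(C)O2
F6 | step 5 | (R)-4-benzyl-3-[(R)-2-(7-methoxy-2,2-dimethyl-2H-chromen-6-yl)propanoyl]oxazolidin-2-one | COc1cc2c(cc1[C@@H](C)C(=O)N1[C@H](Cc3ccccc3)COC1=O)C=CC(C)(C)O2
F7 | step 10 | tert-butyl{[1-(6-{[tert-butyl(dimethyl)silyl]oxy}benzofuran-5-yl)vinyl]oxy}dimethylsilane | C=C(O[Si](C)(C)C(C)(C)C)c1cc2ccoc2cc1O[Si](C)(C)C(C)(C)C
F8 | step 10 | [6-(tert-butyldimethylsilyloxy)-5-(1-(tert-butyldimethylsilyloxy)vinyl)benzofuran-2-yl]lithium | C=C(O[Si](C)(C)C(C)(C)C)c1cc2cc([Li])oc2cc1O[Si](C)(C)C(C)(C)C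
F9 | step 10 | lithium (S,Z)-1-[6-(tert-butyldimethylsilyloxy)-5-(1-(tert-butyldimethylsilyloxy)vinyl)benzofuran-2-yl]-3-(7-methoxy-2,2-dimethyl-2H-chromen-6-yl)but-1-en-1-olate | COc1cc2c(cc1[C@@H](C)/C=C(\O[Li])c1cc3cc(C(=C)O[Si](C)(C)C(C)(C)C)c(O[Si](C)(C)C(C)(C)C)cc3o1)C=CC(C)(C)O2
F10 | step 10 | (S,Z)-1-[6-(tert-butyldimethylsilyloxy)-5-(1-(tert-butyldimethylsilyloxy)vinyl)benzofuran-2-yl]-3-(7-methoxy-2,2-dimethyl-2H-chromen-6-yl)but-1-en-1-yl trifluoromethanesulfonate | COc1cc2c(cc1[C@@H](C)/C=C(\OS(=O)(=O)C(F)(F)F)c1cc3cc(C(=C)O[Si](C)(C)C(C)(C)C)c(O[Si](C)(C)C(C)(C)C)cc3o1)C=CC(C)(C)O2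
F11 | step 10 | tert-butyl{[1-(6-{[tert-butyl(dimethyl)silyl]oxy}-2-[(S,E)-4-(7-methoxy-2,2-dimethyl-2H-chromen-6-yl)pent-2-en-2-yl]benzofuran-5-yl)vinyl]oxy}dimethylsilane | COc1cc2c(cc1[C@@H](C)/C=C(\C)c1cc3cc(C(=C)O[Si](C)(C)C(C)(C)C)c(O[Si](C)(C)C(C)(C)C)cc3o1)C=CC(C)(C)O2
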